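The numbers in the tables were generated by integration for an exercise, noise included.

The east run, colder than the north run, needs longer for a like climb in product, and that stretch of time is the number you need for this flask.

the same everywhere: starting material 0.80 M

|  | reagent | temperature | remark | time |
|---|---|---|---|---|
| north | 1.1 equiv | 5 °C | the very flask that is asked about, followed so far |  |
| east | 1.1 equiv | −10 °C | run made earlier |  |
| flask | 1.10 equiv | 5 °C |  | 30 min |

| run | time / min | product / % | starting material / % |
|---|---|---|---|
| north | 1.33 | 38.1 | 5.7 |
| north | 2.50 | 44.0 | 3.7 |
| north | 5.00 | 49.4 | 1.3 |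
| north | 10.0 | 57.2 | 3.2 |
| north | 20.0 | 63.6 | 0.7 |
| east | 3.00 | 36.0 | 17.1 |
| east | 5.00 | 41.4 | 6.5 |
| east | 10.0 | 45.1 | 1.0 |
| east | 20.0 | 48.6 | 1.7 |
| east | 40.0 | 54.6 | 2.6 |

(each reading ± 1 percentage point)

- epsilon: change nothing and wait 1.0 h more
- eta: at 30 min take out 90% of the product then present, then wait 1.0 h
- delta: at 30 min raise the temperature by 15 K, then wait 1.0 h

* product, in percent of the starting material first charged, at 30 min
* the option that brings most further product ("none" if no option brings more than 2 percentage points) (epsilon / eta / delta / none)
* product present, with what was taken out counted in, in percent of the starting material first charged, after eta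
* product present, with what was taken out counted in, in percent of the starting material first charged, after delta

- product taken out counts as made

At 20.0 min the north run shows 63.6% of the charge as product and 0.7% as starting material, so 35.7% sits unseen, in a resting state that you watch draining. Over about the same product range north rises 7.8 percentage points from 5.00 min to 10.0 min, and east rises 6 points from 20.0 min to 40.0 min. The ratio of those slopes is 5.20, the clock factor: the minutes of slow phase at −10 °C that one minute at 5 °C does the work of. It is a reading, since each rise carries 1.4 points of scatter.

Is one number enough? Not early. North's 1.33 min maps to 6.92 min of east, yet east had 41.4% at 5.00 min, against north's 38.1%. So the factor serves the slow phase.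

Delta's 15 K is that same gap, so I count its 1.0 h as 312 min of waiting. North's last gain per doubling of time, 6.4 points, then gives me 67.3% at 30 min, 77.5% after epsilon and 89.8% after delta. I count eta as plain waiting.

The forecast, which differs from me, gives 66%, eta, 84% and 69%, reasoning that “Heating mainly speeds arrival at a similar plateau”.

The flask gives 67.4% at 30 min, and delta brings most: 28 points, against 15 points for epsilon and 15 points for eta. The totals are 82.1% after eta and 95.8% after delta.

    starting material ⇌ intermediate A (K = 2.90, k = 0.0300 s⁻¹, Ea = 82.0 kJ mol⁻¹, ΔH = −37.0 kJ mol⁻¹)
    starting material + reagent → product (k = 0.0290 L mol⁻¹ s⁻¹, Ea = 62.0 kJ mol⁻¹)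
    starting material ⇌ intermediate B (K = 29.0, k = 0.0150 s⁻¹, Ea = 78.0 kJ mol⁻¹, ΔH = −4.00 kJ mol⁻¹)
    (constants at 5 °C)

Left at 5 °C, this flask stands at 95.4% after 300 min, beside the 95.8% from delta's hour, which the clock factor counted as 312 min. The neighbouring flask, this one run at −20 °C, lies 0.667 of a 15 K step below east, so the factor becomes 3.00, and the east reading of 45.1% at 10.0 min is what I carry to that flask at 30.0 min. The neighbouring flask holds 49.3% product at 30.0 min, 4.2 points above that reading, in the direction of the early gap, with 19.0% as intermediate B and 29.9% as intermediate A.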